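**Strategy**

Ring A (C1–C5) holds a carbinol at C2, a methylene at C3 and the isopropyl-bearing tertiary carbinol at C4: the pattern of a 4-hydroxycyclopent-2-enone, which a furfuryl alcohol delivers by oxa-Piancatelli rearrangement. The precursor is a flat trisubstituted furan, (5-isopropyl-3-methylfuran-2-yl)methanol. In one enantioselective dearomatising operation water adds to the isopropyl-bearing furan carbon and the former CH2OH carbon (C3) closes onto it (C3–C4 bond), giving ring A with the C4 stereocentre, the C2 carbonyl and a C1=C5 enone. C4 then relays all stereocentres: photocycloaddition and glycol cleavage plant C6 and C10 cis on C5 and C1, and two carbonyl additions plus ring-closing metathesis build ring B.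

Key step: step 3

Numbering and faces: daucane numbering is used from compound 5 on (C1 = methyl-bearing ring-fusion carbon, C2 = CHOH, C3 = CH2, C4 = C(OH)CH(CH3)2, C5 = ring-fusion CH, C6 and C10 = acyloxy carbons, C7 = CH2, C8 and C9 = epoxide carbons). β is the face of ring A that carries the C4 oxygen; α is the face that carries 1-CH3 and 5-H. In the bicyclic compounds the same labels refer to the flat drawing of the cis-fused bicycle.

**Route**

Step 1
Reactants: 1 methyl 3-methylfuran-2-carboxylate
Product: 2 methyl 5-isopropyl-3-methylfuran-2-carboxylate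
Conditions: 2-chloropropane, AlCl3, CH2Cl2, 0 °C to rt
Reagents that add atoms: 2-chloropropane, CC(C)Cl
Why: Friedel–Crafts alkylation, in which the free furan α-position C5 is the most nucleophilic site of the 2-acylfuran and the ester deactivates the product against a second alkylation.

Step 2
Reactants: 2 methyl 5-isopropyl-3-methylfuran-2-carboxylate
Product: 3 (5-isopropyl-3-methylfuran-2-yl)methanol
Conditions: LiAlH4, Et2O, 0 °C
Reagents that add atoms: none
Why: Hydride reduction of the ester gives the primary furfuryl alcohol needed for ionisation; no stereocentre is involved.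

Step 3
Reactants: 3 (5-isopropyl-3-methylfuran-2-yl)methanol
Product: 5 (R)-4-hydroxy-4-isopropyl-2-methylcyclopent-2-en-1-one, via ring-opened dienol 4 (not isolated)
Conditions: (R)-3,3′-bis(2,4,6-triisopropylphenyl)-1,1′-binaphthyl-2,2′-diyl N-triflylphosphoramide (5 mol%), H2O (10 equiv), CHCl3, 40 °C
Reagents that add atoms: water, O
Why: Proposed new method: acid ionises the furfuryl alcohol to a 2-methylenefuranium ion, water adds at the isopropyl-bearing furan carbon, the hemiketal opens to dienol 4, and its O-protonated form, a 1,4-dihydroxypentadienyl cation paired with the chiral phosphoramide anion, undergoes 4π-conrotatory electrocyclisation in which the former CH2OH carbon (C3) bonds to the carbonyl carbon (C4), followed by proton loss to the enone. The racemic oxa-Piancatelli rearrangement of 5-alkylfurfuryl alcohols is known, and the closest known asymmetric reactions are the chiral Brønsted acid-catalysed aza-Piancatelli rearrangement and Nazarov cyclisation, which steer the same kind of electrocyclisation through a chiral counter-anion. Ring A closes by this pentadienyl-cation electrocyclisation, equivalent to a 5-enolexo aldol of the enol onto the protonated isobutyryl ketone. The only new stereocentre, C4, is set by the sense of conrotation, that is by which face of the C4 carbonyl the enol terminus attacks, and this should be controlled by hydrogen bonding of both hydroxyls to the chiral anion; the catalyst antipode that gives (R)-5 would be used. The step needs water to attack the isopropyl-bearing furan carbon and the cation not to oligomerise: the nucleophilic furan α-position is blocked by isopropyl, and the 3-methyl and 5-isopropyl groups stabilise the cation so that the primary alcohol ionises under mild conditions.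

Step 4
Reactants: 5 (R)-4-hydroxy-4-isopropyl-2-methylcyclopent-2-en-1-one; 6 vinylene carbonate
Product: 7 cis-anti-cis photoadduct (ring A 2-ketone fused at C1–C5 to a cyclobutane carrying the cyclic carbonate on C10 and C6)
Conditions: hν (350 nm), 6 (10 equiv), acetone, −20 °C
Reagents that add atoms: none
Why: Enone–alkene [2+2] photocycloaddition through the enone triplet: the five-membered enone enforces a cis ring fusion and the alkene should add to the C1=C5 face anti to the C4 isopropyl group, which sets C1 (1α-CH3) and C5 (5α-H) and places C10 and C6 cis on the β face; the configuration at the two carbonate carbons is lost in step 7, so the anti isomer drawn and any syn isomer converge.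

Step 5
Reactants: 7 cis-anti-cis photoadduct
Product: 8 2α-hydroxy photoadduct (trans-2α,4β-diol carbonate)
Conditions: Me4NBH(OAc)3, MeCN/AcOH (1:1), −25 °C
Reagents that add atoms: none
Why: Evans–Saksena directed reduction: the C4 hydroxyl binds the borohydride and delivers hydride intramolecularly to the β face of the C2 ketone, which should give the trans-1,3-diol (2α-OH).

Step 6
Reactants: 8 2α-hydroxy photoadduct
Product: 9 2α,4β-bis(triethylsilyl) ether of 8
Conditions: Et3SiOSO2CF3, 2,6-lutidine, CH2Cl2, 0 °C to rt
Reagents that add atoms: triethylsilyl trifluoromethanesulfonate, CC[Si](CC)(CC)OS(=O)(=O)C(F)(F)F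
Why: Silylation with the silyl triflate masks the hindered secondary and the tertiary hydroxyl, so that the C2 oxygen stays protected through the later esterification and the C4 oxygen cannot add to or leave from the carbonyl intermediates.

Step 7
Reactants: 9 2α,4β-bis(triethylsilyl) ether of 8
Product: 11 1α-methyl-4α-isopropyl-2α,4β-bis(triethylsilyloxy)cyclopentane-1β,5β-dicarbaldehyde, via cyclobutanediol 10 (not isolated)
Conditions: NaOH, THF/H2O, 0 °C to rt; NaH2PO4 to pH 7; then NaIO4, 0 °C
Reagents that add atoms: none
Why: Base hydrolysis of the cyclic carbonate and Malaprade glycol cleavage of the cis-cyclobutanediol cut the C6–C10 bond and release the two cis formyl groups; neutral pH during the cleavage avoids epimerisation at C5.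

Step 8
Reactants: 11 cis-dialdehyde
Product: 12 (6S)-6-(2-methylallyl) lactol (C6–O–C10 hemiacetal; anomer mixture)
Conditions: (−)-B-(2-methylallyl)diisopinocampheylborane (1.1 equiv), Et2O, −78 °C; then NaBO3·4H2O, THF/H2O, rt
Reagents that add atoms: (−)-B-(2-methylallyl)diisopinocampheylborane (from (+)-α-pinene), C[C@H]1[C@H](B(CC(C)=C)[C@@H]3C[C@@H]4C[C@H]([C@H]3C)C4(C)C)C[C@@H]2C[C@H]1C2(C)C
Why: Brown asymmetric allylboration: the reagent should attack the Si face of the C6 formyl group, which sits on a CH carbon and is less shielded than the C10 formyl group on quaternary C1 next to the C2 silyl ether, setting 6S under reagent control, and the new hydroxyl closes onto the cis C10 formyl group as a lactol.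

Step 9
Reactants: 12 (6S)-lactol
Product: 13 (6S,10S)-diene-diol (C1 carries CH(OH)CH=CH2 and C5 carries CH(OH)CH2C(CH3)=CH2)
Conditions: CH2=CHMgBr (3 equiv), THF, −78 to 0 °C
Reagents that add atoms: vinylmagnesium bromide, C=C[Mg]Br
Why: Grignard addition to the open hydroxy-aldehyde form of the lactol: in the magnesium chelate between the C6 alkoxide and the C10 carbonyl the nucleophile should attack anti to the C2 branch and past the C1 methyl group (Felkin–Anh), giving the 10S carbinol.

Step 10
Reactants: 13 (6S,10S)-diene-diol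
Product: 14 2α,4β-bis(triethylsilyloxy)dauc-8-ene-6α,10β-diol
Conditions: second-generation Grubbs catalyst (H2IMes)(PCy3)Cl2Ru=CHPh (5 mol%), CH2Cl2, 40 °C
Reagents that add atoms: none
Why: Ring-closing metathesis of the vinyl carbinol with the 1,1-disubstituted methallyl alkene closes seven-membered ring B and forms the trisubstituted C8=C9 alkene, helped by the cis arrangement of the two chains on ring A.

Step 11
Reactants: 14 dauc-8-ene-6α,10β-diol
Product: 15 8β,9β-epoxy-2α,4β-bis(triethylsilyloxy)daucane-6α,10β-diol
Conditions: VO(acac)2 (5 mol%), t-BuOOH, CH2Cl2, 0 °C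
Reagents that add atoms: tert-butyl hydroperoxide, CC(C)(C)OO
Why: Vanadium-catalysed hydroxyl-directed epoxidation: the allylic C10 hydroxyl binds the metal peroxide and delivers oxygen to the alkene face syn to itself (β), which should outrun delivery from the homoallylic C6 hydroxyl on the opposite face.

Step 12
Reactants: 15 epoxy diol; 16 angelic acid
Product: 17 8β,9β-epoxy-2α,4β-bis(triethylsilyloxy)daucane-6α,10β-diyl bis[(Z)-2-methylbut-2-enoate]
Conditions: 16 (6 equiv), 2,4,6-trichlorobenzoyl chloride, Et3N, toluene, rt; then 15, 75 °C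
Reagents that add atoms: none
Why: Yamaguchi esterification through the mixed anhydride acylates both secondary hydroxyls without a base strong enough to isomerise the (Z)-enoate, while the C2 and C4 oxygens are silylated and inert.

Step 13
Reactants: 17 bis-angelate bis(silyl ether)
Product: 18 CNP0265715.3 (target)
Conditions: Bu4NF, AcOH (1:1), THF, 0 °C to rt
Reagents that add atoms: none
Why: Buffered fluoride desilylation cleaves both triethylsilyl ethers under near-neutral conditions that the angelate esters and the epoxide should survive, with no change at any stereocentre.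

**Compound list**

1 | methyl 3-methylfuran-2-carboxylate | COC(=O)c1occc1C | starting material
2 | methyl 5-isopropyl-3-methylfuran-2-carboxylate | COC(=O)c1oc(C(C)C)cc1C | intermediate
3 | (5-isopropyl-3-methylfuran-2-yl)methanol | OCc1oc(C(C)C)cc1C | intermediate
4 | (4Z)-6-hydroxy-2,5-dimethylhepta-4,6-dien-3-one (ring-opened dienol) | C=C(O)/C(C)=C\C(=O)C(C)C | intermediate
5 | (R)-4-hydroxy-4-isopropyl-2-methylcyclopent-2-en-1-one | CC1=C[C@](O)(C(C)C)CC1=O | intermediate
6 | vinylene carbonate (1,3-dioxol-2-one) | O=C1OC=CO1 | starting material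
7 | cis-anti-cis photoadduct: 4β-hydroxy-4α-isopropyl-1α-methyl ring A 2-ketone, fused at C1–C5 (5α-H) to a cyclobutane whose C10 and C6 carry a cyclic carbonate anti to ring A | C[C@@]12C(=O)C[C@@](O)(C(C)C)[C@@H]1[C@H]3OC(=O)O[C@@H]23 | intermediate
8 | 2α-hydroxy photoadduct (2α,4β-diol of 7) | C[C@@]12[C@@H](O)C[C@@](O)(C(C)C)[C@@H]1[C@H]3OC(=O)O[C@@H]23 | intermediate
9 | 2α,4β-bis(triethylsilyl) ether of 8 | C[C@@]12[C@@H](O[Si](CC)(CC)CC)C[C@@](O[Si](CC)(CC)CC)(C(C)C)[C@@H]1[C@H]3OC(=O)O[C@@H]23 | intermediate
10 | cyclobutane-cis-6,10-diol from hydrolysis of 9 | C[C@@]12[C@@H](O[Si](CC)(CC)CC)C[C@@](O[Si](CC)(CC)CC)(C(C)C)[C@@H]1[C@@H](O)[C@H]2O | intermediate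
11 | 1α-methyl-4α-isopropyl-2α,4β-bis(triethylsilyloxy)cyclopentane-1β,5β-dicarbaldehyde | O=C[C@]1(C)[C@@H](O[Si](CC)(CC)CC)C[C@@](O[Si](CC)(CC)CC)(C(C)C)[C@@H]1C=O | intermediate
12 | (6S)-6-(2-methylallyl) lactol between the C6 hydroxyl and the C10 formyl group, cis-fused to ring A, mixture of C10 anomers | OC1O[C@@H](CC(C)=C)[C@@H]2[C@@]1(C)[C@@H](O[Si](CC)(CC)CC)C[C@@]2(O[Si](CC)(CC)CC)C(C)C | intermediate
13 | (6S,10S)-diene-diol: ring A with C1 bearing CH3 (α) and CH(OH)CH=CH2 (β), C5 bearing CH(OH)CH2C(CH3)=CH2 (β), 2α,4β-bis(triethylsilyloxy), 4α-isopropyl | C=C[C@H](O)[C@@]1(C)[C@@H]([C@@H](O)CC(C)=C)[C@](O[Si](CC)(CC)CC)(C(C)C)C[C@@H]1O[Si](CC)(CC)CC | intermediate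
14 | 2α,4β-bis(triethylsilyloxy)dauc-8-ene-6α,10β-diol (1α-CH3, 5α-H, cis-fused) | O[C@H]1CC(C)=C[C@H](O)[C@@]2(C)[C@@H]1[C@](O[Si](CC)(CC)CC)(C(C)C)C[C@@H]2O[Si](CC)(CC)CC | intermediate
15 | 8β,9β-epoxy-2α,4β-bis(triethylsilyloxy)daucane-6α,10β-diol | O[C@H]1C[C@]2(C)O[C@@H]2[C@H](O)[C@@]2(C)[C@@H]1[C@](O[Si](CC)(CC)CC)(C(C)C)C[C@@H]2O[Si](CC)(CC)CC | intermediate
16 | angelic acid, (Z)-2-methylbut-2-enoic acid | C/C=C(/C)C(=O)O | starting material
17 | 8β,9β-epoxy-2α,4β-bis(triethylsilyloxy)daucane-6α,10β-diyl bis[(Z)-2-methylbut-2-enoate] | C/C=C(/C)C(=O)O[C@H]1C[C@]2(C)O[C@@H]2[C@H](OC(=O)/C(C)=C\C)[C@@]2(C)[C@@H]1[C@](O[Si](CC)(CC)CC)(C(C)C)C[C@@H]2O[Si](CC)(CC)CC | intermediate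
18 | CNP0265715.3: 8β,9β-epoxy-2α,4β-dihydroxydaucane-6α,10β-diyl bis[(Z)-2-methylbut-2-enoate], 1α-CH3, 5α-H, cis-fused; (1S,2S,4R,5S,6S,8S,9R,10R) in daucane numbering | C/C=C(/C)C(=O)O[C@H]1C[C@]2(C)O[C@@H]2[C@H](OC(=O)/C(C)=C\C)[C@@]2(C)[C@@H]1[C@](O)(C(C)C)C[C@@H]2O | target

**Step count and risks**

Total step count: 13. Longest linear sequence: 13 steps (from 1).

Steps most likely to fail:

Step 3. The chiral counter-anion may fail to control the sense of ring closure because the uncatalysed rearrangement competes, and the furfuryl cation may oligomerise. The fallback uses known chemistry and sets out from 3. The thermal oxa-Piancatelli rearrangement (H2O/dioxane, NaH2PO4 buffer, 100 °C) should give racemic 4-hydroxy-4-isopropyl-2-methylcyclopent-2-en-1-one F1. CBS reduction under reagent control ((R)-Me-CBS oxazaborolidine, BH3·SMe2, THF) should turn the two enantiomers into separable diastereomers, (1S,4R)-4-isopropyl-2-methylcyclopent-2-ene-1,4-diol F2 (trans) and (1S,4S)-4-isopropyl-2-methylcyclopent-2-ene-1,4-diol F3 (cis). After chromatography, MnO2 in CH2Cl2 re-oxidises the allylic alcohol of F2 and the route is rejoined at 5.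

Step 9. The vinyl addition at C10 may show poor facial selectivity, or select the wrong face if the C2 silyl ether rather than the C6 alkoxide organises the magnesium. The fallback sets out from 12. The addition product enriched in the C10 epimer, (6S,10R)-diene-diol F4, is cyclised by the same metathesis to 2α,4β-bis(triethylsilyloxy)dauc-8-ene-6α,10α-diol F5. MnO2 oxidises only the allylic C10 carbinol to 6α-hydroxy-2α,4β-bis(triethylsilyloxy)dauc-8-en-10-one F6. CBS reduction under reagent control ((R)-Me-CBS oxazaborolidine, catecholborane, with quaternary C1 as the large group) should give the 10β-alcohol and rejoin the route at 14.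

Step 12. Acylation of the neopentyl C10 carbinol may be incomplete, and the angelate may isomerise to the tiglate geometry at the temperature needed. The fallback sets out from 15. Acylation with 2-[bis(2,2,2-trifluoroethoxy)phosphoryl]propanoic acid (EDC·HCl, DMAP, CH2Cl2) gives the 6α,10β-bis(phosphonopropanoate) F7. A double Still–Gennari olefination (KN(SiMe3)2, 18-crown-6, acetaldehyde, THF, −78 °C) builds both (Z)-2-methylbut-2-enoates under kinetic control and rejoins the route at 17.

**Further compounds**

F1 | step 3 | racemic 4-hydroxy-4-isopropyl-2-methylcyclopent-2-en-1-one | CC1=CC(O)(C(C)C)CC1=O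
F2 | step 3 | (1S,4R)-4-isopropyl-2-methylcyclopent-2-ene-1,4-diol | CC1=C[C@](O)(C(C)C)C[C@@H]1O
F3 | step 3 | (1S,4S)-4-isopropyl-2-methylcyclopent-2-ene-1,4-diol | CC1=C[C@@](O)(C(C)C)C[C@@H]1O
F4 | step 9 | (6S,10R)-diene-diol, C10 epimer of 13 | C=C[C@@H](O)[C@@]1(C)[C@@H]([C@@H](O)CC(C)=C)[C@](O[Si](CC)(CC)CC)(C(C)C)C[C@@H]1O[Si](CC)(CC)CC
F5 | step 9 | 2α,4β-bis(triethylsilyloxy)dauc-8-ene-6α,10α-diol | O[C@H]1CC(C)=C[C@@H](O)[C@@]2(C)[C@@H]1[C@](O[Si](CC)(CC)CC)(C(C)C)C[C@@H]2O[Si](CC)(CC)CC
F6 | step 9 | 6α-hydroxy-2α,4β-bis(triethylsilyloxy)dauc-8-en-10-one | O[C@H]1CC(C)=CC(=O)[C@@]2(C)[C@@H]1[C@](O[Si](CC)(CC)CC)(C(C)C)C[C@@H]2O[Si](CC)(CC)CC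
F7 | step 12 | 8β,9β-epoxy-2α,4β-bis(triethylsilyloxy)daucane-6α,10β-diyl bis{2-[bis(2,2,2-trifluoroethoxy)phosphoryl]propanoate} | CC(C(=O)O[C@H]1C[C@]2(C)O[C@@H]2[C@H](OC(=O)C(C)P(=O)(OCC(F)(F)F)OCC(F)(F)F)[C@@]2(C)[C@@H]1[C@](O[Si](CC)(CC)CC)(C(C)C)C[C@@H]2O[Si](CC)(CC)CC)P(=O)(OCC(F)(F)F)OCC(F)(F)F
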